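**Retrosynthetic overview**
1. Target 14 ⇐ dimethyl ether 13 by thiolate O-demethylation, the only protecting-group step.
2. 13 ⇐ hydroxy ketone 10: one operation closes the pyran (hemiketal → 2H-pyran) and, by intramolecular [2+2], the cyclopentane and the cyclobutane; the three CH stereocentres follow from the carbinol centre.
3. 10 ⇐ diazo ketone 8 + (R)-linalool 9: the C11–vinyl bond is made by hydroxyl-directed C–H alkylation; the chiral pool supplies the O-bearing quaternary carbon and its C–O bond is never broken.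
4. 8 ⇐ dibenzoxepinone 5 (iodination, Stille prenylation, diazo transfer); 5 ⇐ acid 3 by Friedel–Crafts closure; 3 ⇐ 1 + 2 by Ullmann ether synthesis.
5. Ring order: rings A and B bought → oxepinone ring → pyran + cyclopentane + cyclobutane together.

Assumption: commercial (R)-(−)-linalool of ≥97% ee is used; its carbinol carbon has the same spatial arrangement (R) as the O-bearing quaternary carbon of the target.

**Step 1**
Reactants: 1 2-bromo-4-methoxyphenylacetic acid; 2 3-methoxyphenol
Product: 3 2-[4-methoxy-2-(3-methoxyphenoxy)phenyl]acetic acid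
Conditions: CuI (10 mol%), N,N-dimethylglycine (30 mol%), Cs2CO3 (3 equiv), dioxane, 100 °C
Reagents that add atoms: none
Why: Ullmann-type C–O coupling of the aryl bromide with the phenol, helped by the ortho carboxymethyl group binding monovalent copper; no stereocentre is involved.

**Step 2**
Reactants: 3 2-[4-methoxy-2-(3-methoxyphenoxy)phenyl]acetic acid
Product: 5 3,7-dimethoxydibenzo[b,f]oxepin-10(11H)-one, via mixed trifluoroacetic anhydride 4 (not isolated)
Conditions: TFAA (2 equiv), CH2Cl2, 0 °C to rt; TfOH (5 mol%)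
Reagents that add atoms: none
Why: Intramolecular Friedel–Crafts acylation closes the seven-membered ketone on ring B at the carbon ortho to the ether oxygen and para to OMe, the only position that is both reachable and activated.

**Step 3**
Reactants: 5 3,7-dimethoxydibenzo[b,f]oxepin-10(11H)-one
Product: 6 2-iodo-3,7-dimethoxydibenzo[b,f]oxepin-10(11H)-one
Conditions: NIS (1.05 equiv), TFA (10 mol%), MeCN, 0 °C
Reagents that add atoms: N-iodosuccinimide, O=C1CCC(=O)N1I
Why: Electrophilic aromatic iodination goes to C2 of ring A (ortho to OMe, para to the ether oxygen, less hindered than C4), while ring B is deactivated by the conjugated ketone.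

**Step 4**
Reactants: 6 2-iodo-3,7-dimethoxydibenzo[b,f]oxepin-10(11H)-one
Product: 7 3,7-dimethoxy-2-(3-methylbut-2-en-1-yl)dibenzo[b,f]oxepin-10(11H)-one
Conditions: prenylSnBu3 (1.3 equiv), Pd(PPh3)4 (5 mol%), DMF, 90 °C
Reagents that add atoms: tributyl(3-methylbut-2-en-1-yl)stannane, CCCC[Sn](CCCC)(CCCC)CC=C(C)C
Why: Stille cross-coupling of the aryl iodide with the allylic stannane gives the linear prenyl arene under neutral conditions that leave the enolisable ketone alone.

**Step 5**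
Reactants: 7 3,7-dimethoxy-2-(3-methylbut-2-en-1-yl)dibenzo[b,f]oxepin-10(11H)-one
Product: 8 11-diazo-3,7-dimethoxy-2-(3-methylbut-2-en-1-yl)dibenzo[b,f]oxepin-10(11H)-one
Conditions: p-ABSA (1.3 equiv), DBU (1.5 equiv), MeCN, 0 °C to rt
Reagents that add atoms: 4-acetamidobenzenesulfonyl azide, CC(=O)Nc1ccc(cc1)S(=O)(=O)N=[N+]=[N-]
Why: Regitz diazo transfer to the doubly activated (benzylic, α-keto) methylene through its DBU enolate.

**Step 6**
Reactants: 8 11-diazo-3,7-dimethoxy-2-(3-methylbut-2-en-1-yl)dibenzo[b,f]oxepin-10(11H)-one; 9 (R)-(−)-linalool [(3R)-3,7-dimethylocta-1,6-dien-3-ol]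
Product: 10 11-[(1Z,3R)-3-hydroxy-3,7-dimethylocta-1,6-dien-1-yl]-3,7-dimethoxy-2-(3-methylbut-2-en-1-yl)dibenzo[b,f]oxepin-10(11H)-one (both C11 epimers)
Conditions: (C5Me5)Rh(OAc)2 (5 mol%), CsOAc (30 mol%), 9 (3 equiv), ClCH2CH2Cl, 30 °C, slow addition of 8; cold neutral work-up
Reagents that add atoms: none
Why: Proposed new method: acetate-assisted, hydroxyl-directed metalation of the vinyl C–H cis to the carbinol gives a five-membered oxa-rhodacycle of trivalent rhodium, the diazo ketone forms a rhodium carbene that inserts into the Rh–vinyl bond, and protonolysis by AcOH releases the ketone with the Z alkene fixed by the metallacycle and the carbinol stereocentre untouched; the closest known reaction type is (C5Me5)Rh-catalysed C–H alkylation/annulation of acrylamides, acrylic acids and 2-alkenylphenols with α-diazo carbonyl compounds.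

**Step 7**
Reactants: 10 11-[(1Z,3R)-3-hydroxy-3,7-dimethylocta-1,6-dien-1-yl]-3,7-dimethoxy-2-(3-methylbut-2-en-1-yl)dibenzo[b,f]oxepin-10(11H)-one
Product: 13 3,7-di-O-methyl ether of the target cyclol, via cyclic hemiketal 11 (not isolated), via 2H-pyran 12 (not isolated)
Conditions: CSA (10 mol%), 4 Å MS, Ir[dF(CF3)ppy]2(dtbbpy)PF6 (1 mol%), CH2Cl2, −20 °C, 450 nm LEDs
Reagents that add atoms: none
Why: Proposed new method: acid-catalysed ketalisation/dehydration of the δ-hydroxy ketone gives 2H-pyran 12 at a temperature where oxa-6π ring opening (its only racemisation path) is slow, and triplet energy transfer from the trivalent iridium sensitiser to the aryl-conjugated dienol ether triggers a stepwise intramolecular [2+2] photocycloaddition (five-membered ring first, then cyclobutane closure) in which the three-atom tether from the (R)-carbinol carbon allows only the all-cis cage, so the three new CH stereocentres are set by that centre; the closest known reactions are the sensitised photocyclisation of 2H-chromenes to cyclols and the visible-light [2+2] of 1,3-dienes.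

**Step 8**
Reactants: 13 3,7-di-O-methyl ether of the target cyclol
Product: 14 target (CNP0185814.1)
Conditions: NaSEt (8 equiv), DMF, 140 °C; then 1 M HCl
Reagents that add atoms: none
Why: SN2 O-demethylation of both aryl methyl ethers by thiolate frees the phenols without acid, so the prenyl group, the enol ether and the cyclobutane are not attacked and no stereocentre is touched.

**Compound list**
1 | 2-bromo-4-methoxyphenylacetic acid | COc1ccc(CC(=O)O)c(Br)c1 | starting material
2 | 3-methoxyphenol | COc1cccc(O)c1 | starting material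
3 | 2-[4-methoxy-2-(3-methoxyphenoxy)phenyl]acetic acid | COc1ccc(CC(=O)O)c(Oc2cccc(OC)c2)c1 | intermediate
4 | mixed anhydride of 3 with trifluoroacetic acid (not isolated) | COc1ccc(CC(=O)OC(=O)C(F)(F)F)c(Oc2cccc(OC)c2)c1 | intermediate
5 | 3,7-dimethoxydibenzo[b,f]oxepin-10(11H)-one | COc1ccc2c(c1)Oc1cc(OC)ccc1C(=O)C2 | intermediate
6 | 2-iodo-3,7-dimethoxydibenzo[b,f]oxepin-10(11H)-one | COc1c(I)cc2c(c1)Oc1cc(OC)ccc1C(=O)C2 | intermediate
7 | 3,7-dimethoxy-2-(3-methylbut-2-en-1-yl)dibenzo[b,f]oxepin-10(11H)-one | COc1c(CC=C(C)C)cc2c(c1)Oc1cc(OC)ccc1C(=O)C2 | intermediate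
8 | 11-diazo-3,7-dimethoxy-2-(3-methylbut-2-en-1-yl)dibenzo[b,f]oxepin-10(11H)-one | COc1c(CC=C(C)C)cc2c(c1)Oc1cc(OC)ccc1C(=O)C2=[N+]=[N-] | intermediate
9 | (R)-(−)-linalool, (3R)-3,7-dimethylocta-1,6-dien-3-ol | CC(C)=CCC[C@](C)(C=C)O | starting material
10 | 11-[(1Z,3R)-3-hydroxy-3,7-dimethylocta-1,6-dien-1-yl]-3,7-dimethoxy-2-(3-methylbut-2-en-1-yl)dibenzo[b,f]oxepin-10(11H)-one, C11 epimers | COc1c(CC=C(C)C)cc2c(c1)Oc1cc(OC)ccc1C(=O)C2/C=C\[C@](C)(O)CCC=C(C)C | intermediate
11 | cyclic hemiketal of 10 (not isolated): carbinol O bonded to C10, giving a 2-hydroxy-3,6-dihydro-2H-pyran fused at C10–C11; quaternary carbon R | COc1c(CC=C(C)C)cc2c(c1)Oc1cc(OC)ccc1C3(O)O[C@](C)(CCC=C(C)C)C=CC23 | intermediate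
12 | (R)-2H-pyran (not isolated): pyran fused across C10=C11 of the 3,7-dimethoxy-2-prenyl-dibenzo[b,f]oxepine, O on C10, CH=CH on C11, sp3 carbon bearing CH3 and 4-methylpent-3-enyl | COc1c(CC=C(C)C)cc2c(c1)Oc1cc(OC)ccc1C3=C2C=C[C@@](C)(CCC=C(C)C)O3 | intermediate
13 | 3,7-di-O-methyl ether of the target cyclol (cage stereocentres as in 14) | CC(C)=CCc1cc2c(cc1OC)Oc1cc(OC)ccc1C1=C2[C@@H]2[C@H]3[C@H](CC[C@@]3(C)O1)C2(C)C | intermediate
14 | target: 3,7-dihydroxy-2-prenyl-dibenzo[b,f]oxepine fused across C10=C11 to the cyclol cage (pyran O on C10; cyclobutane CH on C11 R; central CH R; cyclobutane/cyclopentane fusion CH S; O-bearing quaternary C R; gem-dimethyl on the cyclobutane) | CC(C)=CCc1cc2c(cc1O)Oc1cc(O)ccc1C1=C2[C@@H]2[C@H]3[C@H](CC[C@@]3(C)O1)C2(C)C | target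

**Step count**
Total: 8 steps. Longest linear sequence: 8 steps (1 → 14); linalool 9 enters at step 6.

**Three steps most likely to fail**

Step 6 (C–H alkylation). It has no direct precedent with a tertiary allylic alcohol. The rhodium alkoxide may undergo β-carbon elimination, linalool may ionise, or 10 may dehydrate early to 12 and racemise at 30 °C. The fallback sets out from 9 and 7 and comes back at 12, replacing the C–H logic by an aldol condensation. Hydroboration of the vinyl group of 9 with 9-BBN and NaOH/H2O2 work-up gives (R)-3,7-dimethyloct-6-ene-1,3-diol F1. TEMPO/PhI(OAc)2 oxidises the primary alcohol to (R)-3-hydroxy-3,7-dimethyloct-6-enal F2. Crossed aldol condensation of 7 with F2 (TiCl4, Et3N, CH2Cl2, −78 to 0 °C) gives 11-[(3R)-3-hydroxy-3,7-dimethyloct-6-en-1-ylidene]-3,7-dimethoxy-2-(3-methylbut-2-en-1-yl)dibenzo[b,f]oxepin-10(11H)-one F3 as an E/Z mixture. Under the light, sensitiser and acid of step 7 the isomers interconvert, and the one with the hydroxyalkyl chain cis to the carbonyl closes to the 2-hydroxy-5,6-dihydro-2H-pyran hemiketal F4. F4 loses water (ionisation at C10, proton loss from the ring CH2) to give 12, which reacts on as in step 7.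

Step 7 (cyclodehydration/[2+2]). If 12 accumulates it can ring-open (thermally or photochemically) and lose its configuration, or the biradical can close the wrong way. The fallback sets out from 10 and comes back at 13, never passing through a 2H-pyran. KN(SiMe3)2 (2.1 equiv, THF, −78 °C) then t-Bu2Si(OTf)2 ties the C10 enol oxygen and the carbinol oxygen into the eight-membered cyclic di-tert-butylsilylene dienol ether F5, whose tether keeps the diene terminus cis. Sensitised irradiation as in step 7 but without acid gives the silylene-bridged cyclobutane F6. HF·pyridine removes silicon to give the δ-hydroxy ketone F7. CSA with 4 Å MS closes it through the cage hemiketal F8 and dehydrates it to 13.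

Step 8 (double demethylation). Hot thiolate on the finished cage may be incomplete or may degrade it. The fallback sets out from 7 and comes back at 14, moving the demethylation to the robust ketone and carrying silyl ethers instead. NaSEt/DMF at 120 °C on 7 gives 3,7-dihydroxy-2-(3-methylbut-2-en-1-yl)dibenzo[b,f]oxepin-10(11H)-one F9. TIPSCl/imidazole gives the bis(triisopropylsilyl) ether F10. Diazo transfer (p-ABSA, DBU) gives the 11-diazo ketone F11. The C–H alkylation of 9 as in step 6 gives the Z-hydroxyalkenyl ketone F12. The conditions of step 7 give, through hemiketal F13 and 2H-pyran F14, the bis(triisopropylsilyl) ether of the target F15. TBAF buffered with AcOH (THF, 0 °C) then frees 14.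

**Further compounds**
F1 | step 6 | (R)-3,7-dimethyloct-6-ene-1,3-diol | CC(C)=CCC[C@](C)(CCO)O
F2 | step 6 | (R)-3-hydroxy-3,7-dimethyloct-6-enal | CC(C)=CCC[C@](C)(CC=O)O
F3 | step 6 | 11-[(3R)-3-hydroxy-3,7-dimethyloct-6-en-1-ylidene]-3,7-dimethoxy-2-(3-methylbut-2-en-1-yl)dibenzo[b,f]oxepin-10(11H)-one | COc1c(CC=C(C)C)cc2c(c1)Oc1cc(OC)ccc1C(=O)C2=CC[C@](C)(O)CCC=C(C)C
F4 | step 6 | 2-hydroxy-5,6-dihydro-2H-pyran hemiketal of F3 | COc1c(CC=C(C)C)cc2c(c1)Oc1cc(OC)ccc1C3(O)O[C@](C)(CCC=C(C)C)CC=C23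
F5 | step 7 | cyclic di-tert-butylsilylene dienol ether of 10 | COc1c(CC=C(C)C)cc2c(c1)Oc1cc(OC)ccc1C3=C2/C=C\[C@@](C)(CCC=C(C)C)O[Si](C(C)(C)C)(C(C)(C)C)O3
F6 | step 7 | silylene-bridged [2+2] adduct | CC(C)=CCc1cc2c(cc1OC)Oc1cc(OC)ccc1C1=C2[C@@H]2[C@H]3[C@H](CC[C@@]3(C)O[Si](C(C)(C)C)(C(C)(C)C)O1)C2(C)C
F7 | step 7 | δ-hydroxy ketone of the bicyclo[3.2.0]heptane | CC(C)=CCc1cc2c(cc1OC)Oc1cc(OC)ccc1C(=O)C2[C@@H]2[C@H]3[C@H](CC[C@@]3(C)O)C2(C)C
F8 | step 7 | cage hemiketal of F7 | CC(C)=CCc1cc2c(cc1OC)Oc1cc(OC)ccc1C1(O)C2[C@@H]2[C@H]3[C@H](CC[C@@]3(C)O1)C2(C)C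
F9 | step 8 | 3,7-dihydroxy-2-(3-methylbut-2-en-1-yl)dibenzo[b,f]oxepin-10(11H)-one | Oc1c(CC=C(C)C)cc2c(c1)Oc1cc(O)ccc1C(=O)C2
F10 | step 8 | bis(triisopropylsilyl) ether of F9 | CC(C)[Si](Oc1c(CC=C(C)C)cc2c(c1)Oc1cc(O[Si](C(C)C)(C(C)C)C(C)C)ccc1C(=O)C2)(C(C)C)C(C)C
F11 | step 8 | 11-diazo ketone of F10 | CC(C)[Si](Oc1c(CC=C(C)C)cc2c(c1)Oc1cc(O[Si](C(C)C)(C(C)C)C(C)C)ccc1C(=O)C2=[N+]=[N-])(C(C)C)C(C)C
F12 | step 8 | Z-hydroxyalkenyl ketone, silyl analogue of 10 | CC(C)[Si](Oc1c(CC=C(C)C)cc2c(c1)Oc1cc(O[Si](C(C)C)(C(C)C)C(C)C)ccc1C(=O)C2/C=C\[C@](C)(O)CCC=C(C)C)(C(C)C)C(C)C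
F13 | step 8 | cyclic hemiketal, silyl analogue of 11 | CC(C)[Si](Oc1c(CC=C(C)C)cc2c(c1)Oc1cc(O[Si](C(C)C)(C(C)C)C(C)C)ccc1C3(O)O[C@](C)(CCC=C(C)C)C=CC23)(C(C)C)C(C)C
F14 | step 8 | (R)-2H-pyran, silyl analogue of 12 | CC(C)[Si](Oc1c(CC=C(C)C)cc2c(c1)Oc1cc(O[Si](C(C)C)(C(C)C)C(C)C)ccc1C3=C2C=C[C@@](C)(CCC=C(C)C)O3)(C(C)C)C(C)C
F15 | step 8 | bis(triisopropylsilyl) ether of 14 | CC(C)=CCc1cc2c(cc1O[Si](C(C)C)(C(C)C)C(C)C)Oc1cc(O[Si](C(C)C)(C(C)C)C(C)C)ccc1C1=C2[C@@H]2[C@H]3[C@H](CC[C@@]3(C)O1)C2(C)C
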